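**Retrosynthetic overview**

- The last bond made is the C6–CH2–C3' bridge, from the 8-acylchromantriol, 6-ethyl-4-hydroxy-5-methylpyran-2-one and a one-carbon iminium electrophile.
- The C8 acyl group comes from a C8 bromide (as aryllithium) and the (S)-Weinreb amide; the C3 carbinol comes from CBS reduction of 5,7-bis(benzyloxy)-2,2-dimethylchroman-3-one.
- Feature the route rests on: in the chroman ring only the C4 methylene separates aromatic C4a from oxygenated C3, so the O1–C2–C3–C4–C4a–C8a ring is a 2,2-dimethylbenzofuran-3(2H)-one ring plus one carbon. C4 is inserted into the aryl–carbonyl bond with trimethylsilyldiazomethane.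
- The benzofuranone comes from phloroglucinol and 2-bromo-2-methylpropanoyl bromide; the pyranone from the dianion of methyl 3-oxopentanoate and a propionyl Weinreb amide.
- Ring order: benzene ring (purchased), then the furanone ring, then its expansion to the dihydropyran ring; the pyranone ring is built separately and attached last.

Key step: step 3

Remark: the SMILES is read as (3S) at the chroman carbinol and (2S) in the 2-methylbutanoyl chain, and the sense of the CBS reduction is assigned by treating the quaternary C2 as the large carbonyl substituent.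

**Route**

Step 1
Reactants: 1 phloroglucinol; 2 2-bromo-2-methylpropanoyl bromide
Product: 4 4,6-dihydroxy-2,2-dimethylbenzofuran-3(2H)-one, via bromoketone 3 (not isolated)
Conditions: AlCl3 (3.5 equiv), PhNO2, 0 °C → rt; aq. HCl work-up; crude 3, NaOAc, EtOH, reflux
Reagents that add atoms: none
Why: Friedel–Crafts C-acylation of the symmetrical, strongly activated arene should give the ortho-hydroxyaryl α-bromo ketone, whose neighbouring phenol then displaces the tertiary α-bromide (5-exo-tet intramolecular Williamson-type O-alkylation) under mild base to close the furanone.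

Step 2
Reactants: 4 4,6-dihydroxy-2,2-dimethylbenzofuran-3(2H)-one
Product: 5 4,6-bis(benzyloxy)-2,2-dimethylbenzofuran-3(2H)-one
Conditions: BnBr (2.5 equiv), K2CO3, DMF, 60 °C
Reagents that add atoms: benzyl bromide, BrCc1ccccc1
Why: Williamson etherification, in which the free 6-OH should react first and the carbonyl-chelated 4-OH follow on warming.

Step 3
Reactants: 5 4,6-bis(benzyloxy)-2,2-dimethylbenzofuran-3(2H)-one; 6 trimethylsilyldiazomethane
Product: 9 5,7-bis(benzyloxy)-2,2-dimethylchroman-3-one, via 4-silyl chroman-3-one 7 (not isolated), via silyl enol ether 8 (not isolated)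
Conditions: BF3·OEt2 (1.5 equiv), CH2Cl2, −78 °C; TMSCHN2 (2 M in hexanes, 1.5 equiv, slow addition), −78 → −20 °C; aq. NaHCO3; then 1 M HCl, THF, rt
Reagents that add atoms: none
Why: Proposed new method: BF3 bound to the C3 carbonyl of 5 should let the diazo carbon of 6 add, and in the β-oxido diazonium so formed the aryl carbon (C3a) shifts to the new carbon as N2 leaves, so that the inserted carbon (chroman C4) ends bonded to C4a and to the carbonyl carbon C3; the closest known reaction type is the Lewis acid-promoted Tiffeneau–Demjanov-type homologation of benzo-fused cycloalkanones with TMSCHN2 (1-indanone to 2-tetralone), which has not been shown on benzofuran-3(2H)-ones. The six-membered oxygen ring is therefore not closed by cyclisation but arises by one-carbon ring expansion (1,2-aryl shift) of the furanone, and no stereocentre is formed. The step needs migration of the aryl carbon and not of C2 (which would give the chroman-4-one); the trioxygenated ring migrates through a well-stabilised phenonium-like transition state, whereas C2 is quaternary, hindered against the silyl group and inductively deactivated by its oxygen. It also needs a single insertion: the benzylic α-silyl ketone 7 should undergo a 1,3 C-to-O silyl shift to enol ether 8, which no longer offers a carbonyl to the diazoalkane, and 5 itself has no enolisable hydrogen. Acidic hydrolysis of 8 (or protodesilylation of any surviving 7) then releases ketone 9. The weak electrophilicity of the doubly alkoxy-conjugated carbonyl is the main uncertainty, which is why a stoichiometric strong Lewis acid is used.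

Step 4
Reactants: 9 5,7-bis(benzyloxy)-2,2-dimethylchroman-3-one
Product: 10 (3S)-5,7-bis(benzyloxy)-2,2-dimethylchroman-3-ol
Conditions: (R)-2-methyl-CBS-oxazaborolidine (20 mol %), BH3·SMe2, THF, −20 °C; MeOH quench
Reagents that add atoms: none
Why: Corey–Bakshi–Shibata reduction, in which the ketone should bind the catalyst with quaternary C2 as the large and the C4 methylene as the small substituent, so that the (R)-catalyst delivers hydride to the face giving the (3S)-carbinol (the sense established for tert-alkyl ketones such as pinacolone).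

Step 5
Reactants: 10 (3S)-5,7-bis(benzyloxy)-2,2-dimethylchroman-3-ol
Product: 11 (3S)-3,5,7-tris(benzyloxy)-2,2-dimethylchroman
Conditions: NaH, BnBr, Bu4NI (cat.), DMF, 0 °C → rt
Reagents that add atoms: benzyl bromide, BrCc1ccccc1
Why: Williamson etherification of the alkoxide masks the carbinol for the organolithium step with a group that leaves later together with the aryl benzyl ethers, and C3 is not touched.

Step 6
Reactants: 11 (3S)-3,5,7-tris(benzyloxy)-2,2-dimethylchroman
Product: 12 (3S)-3,5,7-tris(benzyloxy)-8-bromo-2,2-dimethylchroman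
Conditions: NBS (1.0 equiv), CH2Cl2, −78 → 0 °C
Reagents that add atoms: N-bromosuccinimide, O=C1CCC(=O)N1Br
Why: Electrophilic aromatic bromination, in which C8 (its neighbour O1 tied back in the ring) should be attacked in preference to C6 (between two benzyloxy groups), the site preference known for NBS bromination of 5,7-bis(benzyloxy)flavan-3-ol derivatives.

Step 7
Reactants: 13 (S)-2-methylbutanoic acid
Product: 15 (2S)-N-methoxy-N,2-dimethylbutanamide, via acyl imidazolide 14 (not isolated)
Conditions: CDI, CH2Cl2, 0 °C → rt; then MeNHOMe·HCl, rt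
Reagents that add atoms: N,O-dimethylhydroxylamine hydrochloride, CNOC.Cl; 1,1'-carbonyldiimidazole, O=C(n1ccnc1)n1ccnc1 (imidazolyl of intermediate 14 only)
Why: Weinreb amide formation through the acyl imidazolide, a non-basic activation under which the α-stereocentre should keep its (S) configuration.

Step 8
Reactants: 12 (3S)-3,5,7-tris(benzyloxy)-8-bromo-2,2-dimethylchroman; 15 (2S)-N-methoxy-N,2-dimethylbutanamide
Product: 17 (2S)-2-methyl-1-[(3S)-3,5,7-tris(benzyloxy)-2,2-dimethylchroman-8-yl]butan-1-one, via aryllithium 16 (not isolated)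
Conditions: t-BuLi (2.1 equiv), THF, −78 °C; then 15, −78 → −20 °C; 1 M HCl, 0 °C
Reagents that add atoms: tert-butyllithium, [Li]C(C)(C)C (lithium of intermediate 16 only)
Why: Bromine–lithium exchange followed by Weinreb ketone synthesis, in which the chelated tetrahedral adduct persists until the quench, so over-addition is excluded and the ketone with its (2S) α-centre is not exposed to base.

Step 9
Reactants: 17 (2S)-2-methyl-1-[(3S)-3,5,7-tris(benzyloxy)-2,2-dimethylchroman-8-yl]butan-1-one
Product: 18 (2S)-2-methyl-1-[(3S)-3,5,7-trihydroxy-2,2-dimethylchroman-8-yl]butan-1-one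
Conditions: H2 (1 atm), Pd(OH)2/C, EtOAc–MeOH, rt
Reagents that add atoms: none
Why: Hydrogenolysis of the two aryl benzyl ethers and the alkyl benzyl ether under neutral conditions, which the hydrogen-bonded aryl ketone and both stereocentres should survive.

Step 10
Reactants: 19 methyl 3-oxopentanoate; 20 N-methoxy-N-methylpropanamide
Product: 22 methyl 4-methyl-3,5-dioxoheptanoate, via dilithio dianion 21 (not isolated)
Conditions: LDA (2.2 equiv), THF, −78 → 0 °C; then 20, −78 °C → rt; 1 M HCl
Reagents that add atoms: lithium diisopropylamide, [Li]N(C(C)C)C(C)C (lithium of intermediate 21 only)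
Why: γ-Selective acylation of a β-keto ester dianion at its more basic C4 carbanion, the Weinreb amide giving a stable adduct so that the acidic product does not quench unreacted dianion; the new C4 centre is enolisable and disappears in step 11.

Step 11
Reactants: 22 methyl 4-methyl-3,5-dioxoheptanoate
Product: 23 6-ethyl-4-hydroxy-5-methyl-2H-pyran-2-one
Conditions: DBU (1.2 equiv), toluene, reflux; then 1 M HCl
Reagents that add atoms: none
Why: Base-mediated lactonisation, in which the C5 enol oxygen attacks the ester with loss of methanol and the ring settles as the aromatic 4-hydroxy-2-pyranone tautomer.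

Step 12
Reactants: 23 6-ethyl-4-hydroxy-5-methyl-2H-pyran-2-one; 18 (2S)-2-methyl-1-[(3S)-3,5,7-trihydroxy-2,2-dimethylchroman-8-yl]butan-1-one
Product: 26 6-ethyl-4-hydroxy-5-methyl-3-{[(3S)-3,5,7-trihydroxy-2,2-dimethyl-8-[(2S)-2-methylbutanoyl]chroman-6-yl]methyl}-2H-pyran-2-one (target CNP0361212.1), via Mannich base 24 (not isolated), via methylidene pyranedione 25 (not isolated)
Conditions: 23 (1.5 equiv), Me2N=CH2+ I− (1.5 equiv), MeCN, rt; then 18 (1.0 equiv), 60 °C
Reagents that add atoms: Eschenmoser's salt (N,N-dimethylmethyleneiminium iodide), C=[N+](C)C.[I-]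
Why: Mannich reaction at pyranone C3, thermal loss of dimethylamine to the 3-methylidene-pyran-2,4-dione and Friedel–Crafts-type conjugate addition of C6 (the only unsubstituted carbon of the phloroglucinol ring of 18), followed by rearomatisation, should give the methylene-bridged product without touching either stereocentre.

**Compound list**

1 | phloroglucinol | Oc1cc(O)cc(O)c1 | starting material
2 | 2-bromo-2-methylpropanoyl bromide | CC(C)(Br)C(=O)Br | starting material
3 | 2-bromo-2-methyl-1-(2,4,6-trihydroxyphenyl)propan-1-one | CC(C)(Br)C(=O)c1c(O)cc(O)cc1O | intermediate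
4 | 4,6-dihydroxy-2,2-dimethylbenzofuran-3(2H)-one | CC1(C)Oc2cc(O)cc(O)c2C1=O | intermediate
5 | 4,6-bis(benzyloxy)-2,2-dimethylbenzofuran-3(2H)-one | CC1(C)Oc2cc(OCc3ccccc3)cc(OCc3ccccc3)c2C1=O | intermediate
6 | trimethylsilyldiazomethane | C[Si](C)(C)C=[N+]=[N-] | starting material
7 | 5,7-bis(benzyloxy)-2,2-dimethyl-4-(trimethylsilyl)chroman-3-one (racemic at C4) | CC1(C)Oc2cc(OCc3ccccc3)cc(OCc3ccccc3)c2C([Si](C)(C)C)C1=O | intermediate
8 | 5,7-bis(benzyloxy)-2,2-dimethyl-3-(trimethylsilyloxy)-2H-chromene | CC1(C)Oc2cc(OCc3ccccc3)cc(OCc3ccccc3)c2C=C1O[Si](C)(C)C | intermediate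
9 | 5,7-bis(benzyloxy)-2,2-dimethylchroman-3-one | CC1(C)Oc2cc(OCc3ccccc3)cc(OCc3ccccc3)c2CC1=O | intermediate
10 | (3S)-5,7-bis(benzyloxy)-2,2-dimethylchroman-3-ol | CC1(C)Oc2cc(OCc3ccccc3)cc(OCc3ccccc3)c2C[C@@H]1O | intermediate
11 | (3S)-3,5,7-tris(benzyloxy)-2,2-dimethylchroman | CC1(C)Oc2cc(OCc3ccccc3)cc(OCc3ccccc3)c2C[C@@H]1OCc1ccccc1 | intermediate
12 | (3S)-3,5,7-tris(benzyloxy)-8-bromo-2,2-dimethylchroman | CC1(C)Oc2c(Br)c(OCc3ccccc3)cc(OCc3ccccc3)c2C[C@@H]1OCc1ccccc1 | intermediate
13 | (S)-2-methylbutanoic acid | CC[C@H](C)C(=O)O | starting material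
14 | 1-[(2S)-2-methylbutanoyl]imidazole | CC[C@H](C)C(=O)n1ccnc1 | intermediate
15 | (2S)-N-methoxy-N,2-dimethylbutanamide | CC[C@H](C)C(=O)N(C)OC | intermediate
16 | [(3S)-3,5,7-tris(benzyloxy)-2,2-dimethylchroman-8-yl]lithium | CC1(C)Oc2c([Li])c(OCc3ccccc3)cc(OCc3ccccc3)c2C[C@@H]1OCc1ccccc1 | intermediate
17 | (2S)-2-methyl-1-[(3S)-3,5,7-tris(benzyloxy)-2,2-dimethylchroman-8-yl]butan-1-one | CC[C@H](C)C(=O)c1c(OCc2ccccc2)cc(OCc2ccccc2)c2c1OC(C)(C)[C@@H](OCc1ccccc1)C2 | intermediate
18 | (2S)-2-methyl-1-[(3S)-3,5,7-trihydroxy-2,2-dimethylchroman-8-yl]butan-1-one | CC[C@H](C)C(=O)c1c(O)cc(O)c2c1OC(C)(C)[C@@H](O)C2 | intermediate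
19 | methyl 3-oxopentanoate | CCC(=O)CC(=O)OC | starting material
20 | N-methoxy-N-methylpropanamide | CCC(=O)N(C)OC | starting material
21 | dilithio dianion of methyl 3-oxopentanoate (C2/C4) | C[CH-]C([O-])=CC(=O)OC.[Li+].[Li+] | intermediate
22 | methyl 4-methyl-3,5-dioxoheptanoate (racemic at C4) | CCC(=O)C(C)C(=O)CC(=O)OC | intermediate
23 | 6-ethyl-4-hydroxy-5-methyl-2H-pyran-2-one | CCc1oc(=O)cc(O)c1C | intermediate
24 | 3-[(dimethylamino)methyl]-6-ethyl-4-hydroxy-5-methyl-2H-pyran-2-one | CCc1oc(=O)c(CN(C)C)c(O)c1C | intermediate
25 | 6-ethyl-5-methyl-3-methylidene-2H-pyran-2,4(3H)-dione | CCC1=C(C)C(=O)C(=C)C(=O)O1 | intermediate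
26 | 6-ethyl-4-hydroxy-5-methyl-3-{[(3S)-3,5,7-trihydroxy-2,2-dimethyl-8-[(2S)-2-methylbutanoyl]chroman-6-yl]methyl}-2H-pyran-2-one | CCc1oc(=O)c(Cc2c(O)c3c(c(C(=O)[C@@H](C)CC)c2O)OC(C)(C)[C@@H](O)C3)c(O)c1C | target

**Step count and risks**

Total step count: 12. Longest linear sequence: 9 steps (steps 1–6, 8, 9 and 12 from phloroglucinol); steps 7, 10 and 11 are side branches.

Steps most likely to fail:

1. Step 3 (proposed new method). The doubly alkoxy-conjugated carbonyl may be activated too weakly, so that the diazoalkane decomposes faster than it adds. Migration of C2 instead of the aryl carbon, or a second insertion into the product ketone, could also erode the outcome. The fallback uses known chemistry, sets out from 1 and comes back at 10, by-passing 5 and 9. Dibenzylation of 1 (BnBr, K2CO3, DMF, with separation from the mono- and tri-ethers) should give 3,5-bis(benzyloxy)phenol F1. Condensation of F1 with 3-methylbut-2-enal (ethylenediammonium diacetate cat., toluene, reflux; C-alkylation then oxa-6π electrocyclisation) should give 5,7-bis(benzyloxy)-2,2-dimethyl-2H-chromene F2. Jacobsen epoxidation with the (S,S)-Mn(salen) catalyst (buffered NaOCl, 4-phenylpyridine N-oxide, CH2Cl2, 0 °C) is expected to give (3S,4S)-5,7-bis(benzyloxy)-3,4-epoxy-2,2-dimethylchroman F3. The crude, acid-sensitive F3 is then opened by hydride at the benzylic C4 (LiAlH4, THF, 0 °C), which leaves the C3–O bond intact and should deliver 10.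

2. Step 12. Retro-Mannich exchange of the methylene unit and homo-coupling of the pyranone (methylene-bis-pyranone) may compete with the cross-coupling, and the electrophile may be consumed before the hindered C6 attacks. The fallback reverses the roles of the partners, sets out from 18 and comes back at 26. Compound 18 with Eschenmoser's salt (CH2Cl2, rt) should give the C6 Mannich base (2S)-1-[(3S)-6-[(dimethylamino)methyl]-3,5,7-trihydroxy-2,2-dimethylchroman-8-yl]-2-methylbutan-1-one F5. Heating F5 with excess 23 (dioxane, 90 °C) should release the ortho-quinone methide of the phloroglucinol ring, which 23 traps at its C3.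

3. Step 8. Proton transfer to the hindered aryllithium from the amide α-C–H or from a benzylic ether position may return debrominated 11 and erode the (2S) centre, and addition to the α-branched amide may be slow. The fallback replaces the organometallic by an electrophilic acylation, sets out from 11 (with 13) and comes back at 17. Acid 13 with oxalyl chloride (cat. DMF, CH2Cl2, 0 °C → rt) should give (S)-2-methylbutanoyl chloride F4. Friedel–Crafts acylation of 11 with F4 (SnCl4, CH2Cl2, −78 → −40 °C) should go to C8 under the same steric bias as in step 6. Any ketone that has lost its ortho benzyl group converges on 18 in step 9.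

**Further compounds**

F1 | step 3 | 3,5-bis(benzyloxy)phenol | Oc1cc(OCc2ccccc2)cc(OCc2ccccc2)c1
F2 | step 3 | 5,7-bis(benzyloxy)-2,2-dimethyl-2H-chromene | CC1(C)C=Cc2c(OCc3ccccc3)cc(OCc3ccccc3)cc2O1
F3 | step 3 | (3S,4S)-5,7-bis(benzyloxy)-3,4-epoxy-2,2-dimethylchroman | CC1(C)Oc2cc(OCc3ccccc3)cc(OCc3ccccc3)c2[C@@H]2O[C@H]12
F4 | step 8 | (S)-2-methylbutanoyl chloride | CC[C@H](C)C(Cl)=O
F5 | step 12 | (2S)-1-[(3S)-6-[(dimethylamino)methyl]-3,5,7-trihydroxy-2,2-dimethylchroman-8-yl]-2-methylbutan-1-one | CC[C@H](C)C(=O)c1c(O)c(CN(C)C)c(O)c2c1OC(C)(C)[C@@H](O)C2
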